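**Plan**
- Cuts: both phenolic O–H bonds (MOM ethers), the oxygen on the outer carbonyl carbon (back to a deoxybenzoin CH2), and the C8–CH2 bond of the prenyl group (back to a C8 iodide). The bond from the outer carbon to ring B is undone as a 1,2-aryl shift, which restores one extra carbon and gives a chalcone. The chalcone is cut at Cα=Cβ, and the pyran ring at O1–C2 and C4–C4a.
- Enabling feature: the outer carbon of the C6–C(=O)–C(=O) unit carries ring B, a 4-oxyphenyl ring whose para oxygen lets it bridge and move from Cβ to Cα of an enone.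
- Forward order: the ring A acetophenone is iodinated between its hydroxyls, and the pyran ring (the only ring made) is fused at the last free ring carbon. The chain is joined by Claisen–Schmidt condensation, ring B is shifted, and the old Cβ is lost as formate. Prenyl then replaces iodine, O2 installs the second carbonyl and acid frees the phenols.
- Stereochemistry: derrisdione A has no stereocentre and no alkene with E/Z isomers. The chalcone is E by thermodynamic control; the one stereocentre formed in the key step is racemic and is erased in the next step.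

Key step: step 6

Assumptions: iodination of the starting acetophenone is taken to occur at the ring carbon between the two hydroxyls, as with resorcinol-type phenols; tributyl(3-methylbut-2-en-1-yl)stannane is taken as a purchased reagent; MOM stands for methoxymethyl.

Step 1
Reactants: 1 1-(2,4-dihydroxy-6-methoxyphenyl)ethan-1-one
Product: 2 1-(2,4-dihydroxy-3-iodo-6-methoxyphenyl)ethan-1-one
Conditions: I2 (0.4 equiv), HIO3 (0.2 equiv), EtOH/H2O, 25–40 °C
Reagents that add atoms: iodine, II; iodic acid, OI(=O)=O
Why: Electrophilic aromatic iodination with the I2/HIO3 couple should take the carbon flanked by both hydroxyls, the site at which resorcinols are iodinated, and one equivalent of iodine in total should leave the second free ring carbon untouched.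

Step 2
Reactants: 2 1-(2,4-dihydroxy-3-iodo-6-methoxyphenyl)ethan-1-one; 3 3-methylbut-2-enal
Product: 5 1-(7-hydroxy-8-iodo-5-methoxy-2,2-dimethyl-2H-chromen-6-yl)ethan-1-one, via ortho-quinone methide 4 (not isolated)
Conditions: ethylenediammonium diacetate (0.2 equiv), toluene, 100 °C
Reagents that add atoms: none
Why: Knoevenagel-type condensation of the only free ring carbon (ortho to the unchelated hydroxyl) with the enal gives ortho-quinone methide 4, whose oxa-6π electrocyclisation closes the 2,2-dimethyl-2H-pyran ring, while the iodine blocks the otherwise preferred carbon between the two oxygens.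

Step 3
Reactants: 5 1-(7-hydroxy-8-iodo-5-methoxy-2,2-dimethyl-2H-chromen-6-yl)ethan-1-one
Product: 6 1-[8-iodo-5-methoxy-7-(methoxymethoxy)-2,2-dimethyl-2H-chromen-6-yl]ethan-1-one
Conditions: NaH, MOMCl, DMF, 0 °C to rt
Reagents that add atoms: chloromethyl methyl ether, COCCl
Why: Williamson-type O-alkylation of the sodium phenoxide gives the MOM ether, NaH being chosen because this hydroxyl is hydrogen-bonded to the acetyl group and flanked by iodine.

Step 4
Reactants: 7 4-hydroxybenzaldehyde
Product: 8 4-(methoxymethoxy)benzaldehyde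
Conditions: MOMCl, K2CO3, acetone, rt
Reagents that add atoms: chloromethyl methyl ether, COCCl
Why: Standard MOM ether formation of a phenol removes the acidic hydroxyl before the basic condensation and keeps ring B from being oxidised by trivalent thallium later.

Step 5
Reactants: 6 1-[8-iodo-5-methoxy-7-(methoxymethoxy)-2,2-dimethyl-2H-chromen-6-yl]ethan-1-one; 8 4-(methoxymethoxy)benzaldehyde
Product: 9 (E)-1-[8-iodo-5-methoxy-7-(methoxymethoxy)-2,2-dimethyl-2H-chromen-6-yl]-3-[4-(methoxymethoxy)phenyl]prop-2-en-1-one
Conditions: KOH, EtOH, rt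
Reagents that add atoms: none
Why: Claisen–Schmidt condensation (crossed aldol, then E1cB dehydration) of the methyl ketone enolate with the non-enolisable aldehyde should give the thermodynamically favoured E enone, and MOM ethers, aryl iodide and chromene are inert to KOH.

Step 6
Reactants: 9 (E)-1-[8-iodo-5-methoxy-7-(methoxymethoxy)-2,2-dimethyl-2H-chromen-6-yl]-3-[4-(methoxymethoxy)phenyl]prop-2-en-1-one
Product: 11 rac-1-[8-iodo-5-methoxy-7-(methoxymethoxy)-2,2-dimethyl-2H-chromen-6-yl]-3,3-dimethoxy-2-[4-(methoxymethoxy)phenyl]propan-1-one, via oxythallation adduct 10 (not isolated)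
Conditions: Tl(NO3)3·3H2O (1.1 equiv), MeOH/HC(OMe)3 (3:1), 0 °C to rt; then aq. NaHCO3
Reagents that add atoms: methanol, CO
Why: Electrophilic trivalent thallium adds to the alpha carbon of the enone while methanol adds anti at the benzylic beta carbon (adduct 10); the weak C–Tl bond then heterolyses with loss of monovalent thallium as TlNO3, assisted by the 4-(methoxymethoxy)phenyl ring, which bridges as a phenonium ion and ends on the alpha carbon, and the oxocarbenium ion left on the old beta carbon takes up a second methanol to give the dimethyl acetal. The closest known reaction is the Tl(NO3)3-mediated oxidative 1,2-aryl rearrangement of chalcones to 1,2-diaryl-3,3-dimethoxypropan-1-ones used to make isoflavones. No ring is closed. The new stereocentre (C2 of the propanone) forms without any controlling element, so 11 is racemic, which is harmless because this carbon becomes CH2 and then C=O. The step needs aryl and not aroyl migration, which the para oxygen on ring B secures, and attack at the enone and not at another alkene, which is secured by holding the prenyl group back as the C8 iodide, by the gem-dimethyl group and the peri methoxyl that shield the chromene double bond, and by a small excess of oxidant at low temperature. The C7 hydroxyl is capped as its MOM ether so that it cannot cyclise onto the activated alkene (aurone formation).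

Step 7
Reactants: 11 rac-1-[8-iodo-5-methoxy-7-(methoxymethoxy)-2,2-dimethyl-2H-chromen-6-yl]-3,3-dimethoxy-2-[4-(methoxymethoxy)phenyl]propan-1-one
Product: 14 1-[8-iodo-5-methoxy-7-(methoxymethoxy)-2,2-dimethyl-2H-chromen-6-yl]-2-[4-(methoxymethoxy)phenyl]ethan-1-one, via beta-methoxy enone 12 (not isolated), via formyl ketone 13 (not isolated)
Conditions: KOH (aq., excess), MeOH/1,4-dioxane, reflux, argon; then aq. NH4Cl
Reagents that add atoms: none
Why: Proposed new method: the hydrogen alpha to the ketone of 11 is also benzylic, so hydroxide should remove it and expel methoxide from the acetal carbon (E1cB) to give beta-methoxy enone 12, addition–elimination of hydroxide at its beta carbon should give the enolate of formyl ketone 13, and retro-Claisen attack of hydroxide on the formyl group should release formate and the deoxybenzoin enolate, all without acid so that both MOM ethers stay on; the closest known reaction types are the base-induced loss of methanol from beta-keto acetals and the alkaline ring-opening and deformylation of isoflavones to deoxybenzoins, and the doubly ortho-substituted aryl ketone is too hindered to be cleaved in place of the formyl group.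

Step 8
Reactants: 14 1-[8-iodo-5-methoxy-7-(methoxymethoxy)-2,2-dimethyl-2H-chromen-6-yl]-2-[4-(methoxymethoxy)phenyl]ethan-1-one; 15 tributyl(3-methylbut-2-en-1-yl)stannane
Product: 16 1-[5-methoxy-7-(methoxymethoxy)-2,2-dimethyl-8-(3-methylbut-2-en-1-yl)-2H-chromen-6-yl]-2-[4-(methoxymethoxy)phenyl]ethan-1-one
Conditions: Pd(PPh3)4 (10 mol%), DMF, 90 °C, argon
Reagents that add atoms: none
Why: Stille coupling, in which zerovalent palladium inserts into the C8–I bond, the prenyl group is transferred from tin and reductive elimination from the aryl(prenyl)palladium intermediate at its unsubstituted terminus gives the linear prenyl arene under neutral conditions that leave the enolisable ketone alone.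

Step 9
Reactants: 16 1-[5-methoxy-7-(methoxymethoxy)-2,2-dimethyl-8-(3-methylbut-2-en-1-yl)-2H-chromen-6-yl]-2-[4-(methoxymethoxy)phenyl]ethan-1-one
Product: 18 1-[5-methoxy-7-(methoxymethoxy)-2,2-dimethyl-8-(3-methylbut-2-en-1-yl)-2H-chromen-6-yl]-2-[4-(methoxymethoxy)phenyl]ethane-1,2-dione, via alpha-hydroperoxy ketone 17 (not isolated)
Conditions: DABCO (0.5 equiv), air, DMF, 90 °C
Reagents that add atoms: dioxygen, O=O
Why: Base-catalysed enolate autoxidation of a deoxybenzoin, in which the enolate captures triplet oxygen at the benzylic carbon to give hydroperoxide 17 and base-induced loss of water (Kornblum–DeLaMare type) gives the 1,2-diketone, with both phenols masked so that they can neither quench the peroxyl radicals nor be oxidised themselves.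

Step 10
Reactants: 18 1-[5-methoxy-7-(methoxymethoxy)-2,2-dimethyl-8-(3-methylbut-2-en-1-yl)-2H-chromen-6-yl]-2-[4-(methoxymethoxy)phenyl]ethane-1,2-dione
Product: 19 derrisdione A, 1-[7-hydroxy-5-methoxy-2,2-dimethyl-8-(3-methylbut-2-en-1-yl)-2H-chromen-6-yl]-2-(4-hydroxyphenyl)ethane-1,2-dione
Conditions: 3 M aq. HCl, THF, 45 °C
Reagents that add atoms: none
Why: Acid-catalysed hydrolysis of the two MOM acetals should release both phenols under dilute, mildly warm conditions that prenyl groups and 2,2-dimethylchromenes normally tolerate.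

**Compound list**
1 | 1-(2,4-dihydroxy-6-methoxyphenyl)ethan-1-one (2',4'-dihydroxy-6'-methoxyacetophenone) | COc1cc(O)cc(O)c1C(C)=O | starting material
2 | 1-(2,4-dihydroxy-3-iodo-6-methoxyphenyl)ethan-1-one | COc1cc(O)c(I)c(O)c1C(C)=O | intermediate
3 | 3-methylbut-2-enal (prenal) | CC(C)=CC=O | starting material
4 | (6Z)-4-acetyl-3-hydroxy-2-iodo-5-methoxy-6-(3-methylbut-2-en-1-ylidene)cyclohexa-2,4-dien-1-one (ortho-quinone methide, not isolated) | COC1=C(C(C)=O)C(O)=C(I)C(=O)/C1=C\C=C(C)C | intermediate
5 | 1-(7-hydroxy-8-iodo-5-methoxy-2,2-dimethyl-2H-chromen-6-yl)ethan-1-one | COc1c2C=CC(C)(C)Oc2c(I)c(O)c1C(C)=O | intermediate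
6 | 1-[8-iodo-5-methoxy-7-(methoxymethoxy)-2,2-dimethyl-2H-chromen-6-yl]ethan-1-one | COc1c2C=CC(C)(C)Oc2c(I)c(OCOC)c1C(C)=O | intermediate
7 | 4-hydroxybenzaldehyde | O=Cc1ccc(O)cc1 | starting material
8 | 4-(methoxymethoxy)benzaldehyde | COCOc1ccc(C=O)cc1 | intermediate
9 | (E)-1-[8-iodo-5-methoxy-7-(methoxymethoxy)-2,2-dimethyl-2H-chromen-6-yl]-3-[4-(methoxymethoxy)phenyl]prop-2-en-1-one | COc1c2C=CC(C)(C)Oc2c(I)c(OCOC)c1C(=O)/C=C/c1ccc(OCOC)cc1 | intermediate
10 | anti oxythallation adduct, 2-(dinitratothallio)-1-[8-iodo-5-methoxy-7-(methoxymethoxy)-2,2-dimethyl-2H-chromen-6-yl]-3-methoxy-3-[4-(methoxymethoxy)phenyl]propan-1-one (racemic, one enantiomer drawn, not isolated) | COc1c2C=CC(C)(C)Oc2c(I)c(OCOC)c1C(=O)[C@H]([Tl](O[N+](=O)[O-])O[N+](=O)[O-])[C@H](OC)c1ccc(OCOC)cc1 | intermediate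
11 | rac-1-[8-iodo-5-methoxy-7-(methoxymethoxy)-2,2-dimethyl-2H-chromen-6-yl]-3,3-dimethoxy-2-[4-(methoxymethoxy)phenyl]propan-1-one (racemate) | COc1c2C=CC(C)(C)Oc2c(I)c(OCOC)c1C(=O)C(C(OC)OC)c1ccc(OCOC)cc1 | intermediate
12 | 1-[8-iodo-5-methoxy-7-(methoxymethoxy)-2,2-dimethyl-2H-chromen-6-yl]-3-methoxy-2-[4-(methoxymethoxy)phenyl]prop-2-en-1-one (E/Z mixture, geometry not defined, not isolated) | COc1c2C=CC(C)(C)Oc2c(I)c(OCOC)c1C(=O)C(=COC)c1ccc(OCOC)cc1 | intermediate
13 | 3-[8-iodo-5-methoxy-7-(methoxymethoxy)-2,2-dimethyl-2H-chromen-6-yl]-2-[4-(methoxymethoxy)phenyl]-3-oxopropanal (racemic keto form; present as its potassium enolate, not isolated) | COc1c2C=CC(C)(C)Oc2c(I)c(OCOC)c1C(=O)C(C=O)c1ccc(OCOC)cc1 | intermediate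
14 | 1-[8-iodo-5-methoxy-7-(methoxymethoxy)-2,2-dimethyl-2H-chromen-6-yl]-2-[4-(methoxymethoxy)phenyl]ethan-1-one | COc1c2C=CC(C)(C)Oc2c(I)c(OCOC)c1C(=O)Cc1ccc(OCOC)cc1 | intermediate
15 | tributyl(3-methylbut-2-en-1-yl)stannane | CCCC[Sn](CCCC)(CCCC)CC=C(C)C | starting material
16 | 1-[5-methoxy-7-(methoxymethoxy)-2,2-dimethyl-8-(3-methylbut-2-en-1-yl)-2H-chromen-6-yl]-2-[4-(methoxymethoxy)phenyl]ethan-1-one | COc1c2C=CC(C)(C)Oc2c(CC=C(C)C)c(OCOC)c1C(=O)Cc1ccc(OCOC)cc1 | intermediate
17 | rac-2-hydroperoxy-1-[5-methoxy-7-(methoxymethoxy)-2,2-dimethyl-8-(3-methylbut-2-en-1-yl)-2H-chromen-6-yl]-2-[4-(methoxymethoxy)phenyl]ethan-1-one (racemate, not isolated) | COc1c2C=CC(C)(C)Oc2c(CC=C(C)C)c(OCOC)c1C(=O)C(OO)c1ccc(OCOC)cc1 | intermediate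
18 | 1-[5-methoxy-7-(methoxymethoxy)-2,2-dimethyl-8-(3-methylbut-2-en-1-yl)-2H-chromen-6-yl]-2-[4-(methoxymethoxy)phenyl]ethane-1,2-dione | COc1c2C=CC(C)(C)Oc2c(CC=C(C)C)c(OCOC)c1C(=O)C(=O)c1ccc(OCOC)cc1 | intermediate
19 | derrisdione A, 1-[7-hydroxy-5-methoxy-2,2-dimethyl-8-(3-methylbut-2-en-1-yl)-2H-chromen-6-yl]-2-(4-hydroxyphenyl)ethane-1,2-dione (achiral) | COc1c2c(c(CC=C(C)C)c(O)c1C(=O)C(=O)c1ccc(O)cc1)OC(C)(C)C=C2 | target

Total step count: 10. Longest linear sequence: 9 steps (steps 1, 2, 3, 5, 6, 7, 8, 9, 10); step 4 is a one-step side branch.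

**Steps most likely to fail**

Step 7 (proposed new method). Enolisation of the hindered, twisted aryl ketone may be too slow for methanol to be expelled, so the acetal could survive the alkali, or hydroxide could attack on the ketone side. The fallback uses known chemistry and sets out from 11. Heating 11 in methanolic HCl should hydrolyse the acetal and both MOM ethers and let the freed C7 hydroxyl close onto the aldehyde, giving the isoflavone 7-(4-hydroxyphenyl)-10-iodo-5-methoxy-2,2-dimethyl-2H,6H-pyrano[3,2-g]chromen-6-one F1. Refluxing aqueous NaOH under argon should then open the pyranone and split off formate to give 1-(7-hydroxy-8-iodo-5-methoxy-2,2-dimethyl-2H-chromen-6-yl)-2-(4-hydroxyphenyl)ethan-1-one F2. Chloromethyl methyl ether with K2CO3 in refluxing acetone would put both MOM groups back and return to the route at 14.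

Step 6 (key step). Trivalent thallium may also add to the electron-rich chromene double bond, and the nitric acid released may strip the C7 MOM ether so that the free hydroxyl cyclises. The fallback sets out from 9 and oxidises the enone with a nucleophilic oxidant that an electron-rich alkene ignores. Weitz–Scheffer epoxidation (H2O2, NaOH, MeOH/THF, 0 °C) should give the racemic trans epoxide [8-iodo-5-methoxy-7-(methoxymethoxy)-2,2-dimethyl-2H-chromen-6-yl]{3-[4-(methoxymethoxy)phenyl]oxiran-2-yl}methanone F3. Brief treatment with BF3·OEt2 in CH2Cl2 at low temperature should open it at the benzylic carbon and shift the aroyl group (Meinwald-type rearrangement) to give formyl ketone 13. Aqueous KOH in methanol then removes the formyl group as formate, and the route is rejoined at 14.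

Step 2. Condensation at the carbon next to the methoxyl may be slow, and attack at the iodinated carbon with loss of iodine may compete, giving the wrong ring fusion. The fallback sets out from 2 and builds the pyran ring by a sigmatropic route. O-Alkylation of the unchelated hydroxyl with 3-chloro-3-methylbut-1-yne (CuCl2 catalyst, DBU, MeCN, 0 °C) should give 1-{2-hydroxy-3-iodo-6-methoxy-4-[(2-methylbut-3-yn-2-yl)oxy]phenyl}ethan-1-one F4. Heating F4 in N,N-diethylaniline should trigger a propargyl Claisen rearrangement to the only free ortho carbon, a 1,5-hydrogen shift and oxa-6π ring closure, which returns to the route at 5.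

**Further compounds**
F1 | step 7 | 7-(4-hydroxyphenyl)-10-iodo-5-methoxy-2,2-dimethyl-2H,6H-pyrano[3,2-g]chromen-6-one | COc1c2C=CC(C)(C)Oc2c(I)c2occ(-c3ccc(O)cc3)c(=O)c12
F2 | step 7 | 1-(7-hydroxy-8-iodo-5-methoxy-2,2-dimethyl-2H-chromen-6-yl)-2-(4-hydroxyphenyl)ethan-1-one | COc1c2C=CC(C)(C)Oc2c(I)c(O)c1C(=O)Cc1ccc(O)cc1
F3 | step 6 | [8-iodo-5-methoxy-7-(methoxymethoxy)-2,2-dimethyl-2H-chromen-6-yl]{3-[4-(methoxymethoxy)phenyl]oxiran-2-yl}methanone (racemic trans epoxide, one enantiomer drawn) | COc1c2C=CC(C)(C)Oc2c(I)c(OCOC)c1C(=O)[C@@H]1O[C@H]1c1ccc(OCOC)cc1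
F4 | step 2 | 1-{2-hydroxy-3-iodo-6-methoxy-4-[(2-methylbut-3-yn-2-yl)oxy]phenyl}ethan-1-one | COc1cc(OC(C)(C)C#C)c(I)c(O)c1C(C)=O
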